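**Strategy.** The plan disconnects, in the 1,2,6-trimethylcyclohexene ring, the bond between the methyl-bearing sp2 carbon and the quaternary carbon, and removes that sp2 carbon together with its methyl group. This leaves a (2R,3R)-2,2,3-trisubstituted cyclopentanone, made by catalytic asymmetric conjugate methylation and enolate methylation of a 2-alkylcyclopentenone. In one operation a β-oxido carbenoid ring enlargement with 1,1-dibromoethane inserts the CH3–C unit between the carbonyl carbon and the quaternary α-carbon, and the regiodefined enolate is trapped as the enol triflate. The feature exploited is the ring alkene C(CH3)=CH flanked by the quaternary ring carbon, which is read as a regiodefined α-methyl ketone enolate. A 3-furyl group serves as masked butenolide and is unveiled last.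

Key step: step 7

Remark: 3-(chloromethyl)furan, geranyl chloride and 2-iodocyclopent-2-en-1-one are treated as purchased compounds, and in step 6 the ligand antipode is the one that gives the (3R) centre.

Step 1
Reactants: 1 3-(chloromethyl)furan; 2 geranyl chloride ((2E)-1-chloro-3,7-dimethylocta-2,6-diene)
Product: 4 dendrolasin (3-[(3E)-4,8-dimethylnona-3,7-dien-1-yl]furan), via furan-3-ylmethylmagnesium chloride 3 (not isolated)
Conditions: Mg, THF, 0 °C to rt; then 2, Li2CuCl4 (cat.), THF, 0 °C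
Reagents that add atoms: none
Why: Copper-catalysed cross-coupling of the furylmethyl Grignard reagent with the primary allylic chloride should occur at the α-carbon (SN2) and keep the E geometry.

Step 2
Reactants: 4 dendrolasin
Product: 5 (2E,6E)-9-(furan-3-yl)-2,6-dimethylnona-2,6-dien-1-ol
Conditions: SeO2 (cat.), t-BuOOH, salicylic acid (cat.), CH2Cl2, 0 °C to rt
Reagents that add atoms: selenium dioxide (O=[Se]=O); tert-butyl hydroperoxide (CC(C)(C)OO)
Why: Catalytic SeO2 allylic oxidation (ene reaction then [2,3]-sigmatropic shift) should hydroxylate the (E)-methyl group of the terminal trisubstituted alkene selectively.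

Step 3
Reactants: 5 (2E,6E)-9-(furan-3-yl)-2,6-dimethylnona-2,6-dien-1-ol
Product: 6 (2E,6E)-9-(furan-3-yl)-2,6-dimethylnona-2,6-dienal
Conditions: activated MnO2, CH2Cl2, rt
Reagents that add atoms: none
Why: MnO2 oxidises the primary allylic alcohol chemoselectively to the enal without touching the furan or the alkene geometry.

Step 4
Reactants: 6 (2E,6E)-9-(furan-3-yl)-2,6-dimethylnona-2,6-dienal
Product: 7 3-[(3E,7E)-4,8-dimethyldeca-3,7,9-trien-1-yl]furan
Conditions: Ph3PCH3Br, n-BuLi, THF, 0 °C; then 6, −78 °C to rt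
Reagents that add atoms: methyltriphenylphosphonium bromide (C[P+](c1ccccc1)(c1ccccc1)c1ccccc1.[Br-])
Why: Wittig methylenation of the enal gives the terminal 1,3-diene and creates no new stereo element.

Step 5
Reactants: 7 3-[(3E,7E)-4,8-dimethyldeca-3,7,9-trien-1-yl]furan; 8 2-iodocyclopent-2-en-1-one
Product: 10 2-[(3E,7E)-10-(furan-3-yl)-3,7-dimethyldeca-3,7-dien-1-yl]cyclopent-2-en-1-one, via B-alkyl-9-BBN 9 (not isolated)
Conditions: 9-BBN, THF, 0 °C to rt; then 8, PdCl2(dppf) (cat.), AsPh3 (cat.), Cs2CO3, DMF/THF/H2O, rt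
Reagents that add atoms: none
Why: 9-BBN should hydroborate only the monosubstituted vinyl terminus of the diene at its CH2 carbon, and the primary alkylborane then enters a B-alkyl Suzuki–Miyaura coupling with the α-iodoenone.

Step 6
Reactants: 10 2-[(3E,7E)-10-(furan-3-yl)-3,7-dimethyldeca-3,7-dien-1-yl]cyclopent-2-en-1-one
Product: 12 (2R,3R)-2-[(3E,7E)-10-(furan-3-yl)-3,7-dimethyldeca-3,7-dien-1-yl]-2,3-dimethylcyclopentan-1-one, via bromomagnesium enolate 11 (not isolated)
Conditions: MeMgBr, Cu(OTf)2 (cat.), chiral hydroxyalkyl imidazolinium salt (NHC precursor, cat.), Et2O, −30 to 0 °C; then MeI, HMPA, THF, −30 °C to rt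
Reagents that add atoms: methylmagnesium bromide (C[Mg]Br); iodomethane (CI)
Why: Copper-catalysed asymmetric conjugate addition to the α-substituted cyclic enone sets C3 under catalyst control, and enolate 11 is methylated anti to the new C3 methyl group, so the two methyl groups end up trans at the quaternary C2 (conjugate addition–enolate alkylation).

Step 7
Reactants: 12 (2R,3R)-2-[(3E,7E)-10-(furan-3-yl)-3,7-dimethyldeca-3,7-dien-1-yl]-2,3-dimethylcyclopentan-1-one
Product: 16 (3R,4R)-3-[(3E,7E)-10-(furan-3-yl)-3,7-dimethyldeca-3,7-dien-1-yl]-2,3,4-trimethylcyclohex-1-en-1-yl trifluoromethanesulfonate, via lithium alkoxide adduct 13 (not isolated), via β-oxido carbenoid 14 (not isolated), via lithium enolate 15 (not isolated)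
Conditions: CH3CHBr2, LDA, THF/Et2O, −100 °C; then n-BuLi, −100 to −60 °C; then PhNTf2, −78 °C to rt
Reagents that add atoms: 1,1-dibromoethane (CC(Br)Br); N-phenyl-bis(trifluoromethanesulfonimide) (O=S(=O)(N(c1ccccc1)S(=O)(=O)C(F)(F)F)C(F)(F)F)
Why: LDA deprotonates 1,1-dibromoethane at −100 °C and the resulting 1,1-dibromoethyllithium adds to the ketone of 12; bromine–lithium exchange on adduct 13 gives β-oxido carbenoid 14, in which the quaternary ring carbon shifts from the carbinol carbon to the carbenoid carbon as bromide leaves, so that enolate 15 of the enlarged ring forms with its double bond between the former carbonyl carbon and the new methyl-bearing carbon. The closest known reaction type is the β-oxido carbenoid one-carbon ring enlargement of cyclic ketones with dihalomethyllithium reagents, here with the methyl-substituted carbenoid, followed by ordinary O-triflation of a lithium enolate. The six-membered ring is not closed by a cyclisation but arises by this 1,2-shift of a ring bond (five to six). No new stereocentre forms: the quaternary centre migrates with retention and the neighbouring CH(CH3) centre is a spectator. The step needs migration of the quaternary carbon and not of the ring CH2, which the usual preference of β-oxido carbenoids for the more substituted α-carbon should secure, and it needs O- over C-sulfonylation, which the hindered tetrasubstituted enolate carbon should secure.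

Step 8
Reactants: 16 (3R,4R)-3-[(3E,7E)-10-(furan-3-yl)-3,7-dimethyldeca-3,7-dien-1-yl]-2,3,4-trimethylcyclohex-1-en-1-yl trifluoromethanesulfonate
Product: 17 3-[(3E,7E)-4,8-dimethyl-10-[(1R,6R)-1,2,6-trimethylcyclohex-2-en-1-yl]deca-3,7-dien-1-yl]furan
Conditions: Pd(OAc)2 (cat.), PPh3, HCO2H, Et3N, DMF, 60 °C
Reagents that add atoms: none
Why: Palladium-catalysed formate reduction of the enol triflate replaces OTf by H without moving the double bond and touches no stereocentre.

Step 9
Reactants: 17 3-[(3E,7E)-4,8-dimethyl-10-[(1R,6R)-1,2,6-trimethylcyclohex-2-en-1-yl]deca-3,7-dien-1-yl]furan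
Product: 20 4-[(3E,7E)-4,8-dimethyl-10-[(1R,6R)-1,2,6-trimethylcyclohex-2-en-1-yl]deca-3,7-dien-1-yl]furan-2(5H)-one, via furan endoperoxide 18 (not isolated), via γ-hydroxybutenolide 19 (not isolated)
Conditions: O2, hν, rose bengal (cat.), i-Pr2NEt, CH2Cl2/MeOH, −78 °C; then NaBH4, −78 to 0 °C; then 1 M HCl
Reagents that add atoms: oxygen (O=O)
Why: Singlet oxygen adds [4+2] to the furan much faster than it attacks trisubstituted alkenes, the hindered base opens endoperoxide 18 at the less hindered bridgehead C–H (Kornblum–DeLaMare-type fragmentation) to the β-alkyl γ-hydroxybutenolide 19, and NaBH4 reduces its open aldehyde form so that acid closes the β-substituted butenolide.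

**Compound list**

1 | 3-(chloromethyl)furan | ClCc1ccoc1 | starting material
2 | geranyl chloride, (2E)-1-chloro-3,7-dimethylocta-2,6-diene | CC(C)=CCC/C(C)=C/CCl | starting material
3 | furan-3-ylmethylmagnesium chloride | Cl[Mg]Cc1ccoc1 | intermediate
4 | dendrolasin, 3-[(3E)-4,8-dimethylnona-3,7-dien-1-yl]furan | CC(C)=CCC/C(C)=C/CCc1ccoc1 | intermediate
5 | (2E,6E)-9-(furan-3-yl)-2,6-dimethylnona-2,6-dien-1-ol | OC/C(C)=C/CC/C(C)=C/CCc1ccoc1 | intermediate
6 | (2E,6E)-9-(furan-3-yl)-2,6-dimethylnona-2,6-dienal | O=C/C(C)=C/CC/C(C)=C/CCc1ccoc1 | intermediate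
7 | 3-[(3E,7E)-4,8-dimethyldeca-3,7,9-trien-1-yl]furan | C=C/C(C)=C/CC/C(C)=C/CCc1ccoc1 | intermediate
8 | 2-iodocyclopent-2-en-1-one | O=C1CCC=C1I | starting material
9 | 9-[(3E,7E)-10-(furan-3-yl)-3,7-dimethyldeca-3,7-dien-1-yl]-9-borabicyclo[3.3.1]nonane | B1(CC/C(C)=C/CC/C(C)=C/CCc3ccoc3)C2CCCC1CCC2 | intermediate
10 | 2-[(3E,7E)-10-(furan-3-yl)-3,7-dimethyldeca-3,7-dien-1-yl]cyclopent-2-en-1-one | O=C1CCC=C1CC/C(C)=C/CC/C(C)=C/CCc1ccoc1 | intermediate
11 | bromomagnesium (3R)-2-[(3E,7E)-10-(furan-3-yl)-3,7-dimethyldeca-3,7-dien-1-yl]-3-methylcyclopent-1-en-1-olate | C[C@@H]1CCC(O[Mg]Br)=C1CC/C(C)=C/CC/C(C)=C/CCc1ccoc1 | intermediate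
12 | (2R,3R)-2-[(3E,7E)-10-(furan-3-yl)-3,7-dimethyldeca-3,7-dien-1-yl]-2,3-dimethylcyclopentan-1-one | O=C1CC[C@@H](C)[C@@]1(C)CC/C(C)=C/CC/C(C)=C/CCc1ccoc1 | intermediate
13 | lithium (2R,3R)-1-(1,1-dibromoethyl)-2-[(3E,7E)-10-(furan-3-yl)-3,7-dimethyldeca-3,7-dien-1-yl]-2,3-dimethylcyclopentan-1-olate (C1 epimers) | [Li]OC1(C(C)(Br)Br)CC[C@@H](C)[C@@]1(C)CC/C(C)=C/CC/C(C)=C/CCc1ccoc1 | intermediate
14 | lithium (2R,3R)-1-(1-bromo-1-lithioethyl)-2-[(3E,7E)-10-(furan-3-yl)-3,7-dimethyldeca-3,7-dien-1-yl]-2,3-dimethylcyclopentan-1-olate | [Li]OC1(C(C)(Br)[Li])CC[C@@H](C)[C@@]1(C)CC/C(C)=C/CC/C(C)=C/CCc1ccoc1 | intermediate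
15 | lithium (3R,4R)-3-[(3E,7E)-10-(furan-3-yl)-3,7-dimethyldeca-3,7-dien-1-yl]-2,3,4-trimethylcyclohex-1-en-1-olate | CC1=C(O[Li])CC[C@@H](C)[C@@]1(C)CC/C(C)=C/CC/C(C)=C/CCc1ccoc1 | intermediate
16 | (3R,4R)-3-[(3E,7E)-10-(furan-3-yl)-3,7-dimethyldeca-3,7-dien-1-yl]-2,3,4-trimethylcyclohex-1-en-1-yl trifluoromethanesulfonate | CC1=C(OS(=O)(=O)C(F)(F)F)CC[C@@H](C)[C@@]1(C)CC/C(C)=C/CC/C(C)=C/CCc1ccoc1 | intermediate
17 | 3-[(3E,7E)-4,8-dimethyl-10-[(1R,6R)-1,2,6-trimethylcyclohex-2-en-1-yl]deca-3,7-dien-1-yl]furan | CC1=CCC[C@@H](C)[C@@]1(C)CC/C(C)=C/CC/C(C)=C/CCc1ccoc1 | intermediate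
18 | 5-[(3E,7E)-4,8-dimethyl-10-[(1R,6R)-1,2,6-trimethylcyclohex-2-en-1-yl]deca-3,7-dien-1-yl]-2,3,7-trioxabicyclo[2.2.1]hept-5-ene (bridgehead epimers) | CC1=CCC[C@@H](C)[C@@]1(C)CC/C(C)=C/CC/C(C)=C/CCC1=CC2OOC1O2 | intermediate
19 | 5-hydroxy-4-[(3E,7E)-4,8-dimethyl-10-[(1R,6R)-1,2,6-trimethylcyclohex-2-en-1-yl]deca-3,7-dien-1-yl]furan-2(5H)-one (C5 epimers) | CC1=CCC[C@@H](C)[C@@]1(C)CC/C(C)=C/CC/C(C)=C/CCC1=CC(=O)OC1O | intermediate
20 | 4-[(3E,7E)-4,8-dimethyl-10-[(1R,6R)-1,2,6-trimethylcyclohex-2-en-1-yl]deca-3,7-dien-1-yl]furan-2(5H)-one | CC1=CCC[C@@H](C)[C@@]1(C)CC/C(C)=C/CC/C(C)=C/CCC1=CC(=O)OC1 | target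

**Step count and risks**

Total step count: 9. Longest linear sequence: 9 (steps 1 to 9, from 1 and 2).

Steps most likely to fail:

1. Step 7. The bulky, thermally labile carbenoid may add too slowly to the α-quaternary ketone, so that enolisation or carbenoid decomposition wins, or the ring CH2 may migrate in place of the quaternary carbon. The fallback enlarges the ring on the other side of the carbonyl and brings the vinylic methyl in afterwards. It sets out from 12: trimethylsilyldiazomethane with Me3Al in CH2Cl2 at low temperature should insert CH2 by migration of the less substituted α-carbon and give (2R,3R)-2-[(3E,7E)-10-(furan-3-yl)-3,7-dimethyldeca-3,7-dien-1-yl]-2,3-dimethyl-6-(trimethylsilyl)cyclohexan-1-one F1. Dilute acid on work-up removes silicon to give (2R,3R)-2-[(3E,7E)-10-(furan-3-yl)-3,7-dimethyldeca-3,7-dien-1-yl]-2,3-dimethylcyclohexan-1-one F2. Deprotonation with KHMDS at the only enolisable position and trapping with PhNTf2 should give (5R,6R)-6-[(3E,7E)-10-(furan-3-yl)-3,7-dimethyldeca-3,7-dien-1-yl]-5,6-dimethylcyclohex-1-en-1-yl trifluoromethanesulfonate F3. Iron-catalysed coupling with MeMgBr (Fe(acac)3, THF/NMP) then comes back to the route at 17.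

2. Step 6. Facial control in the methyl transfer to the α-substituted enone may be insufficient, and the hindered magnesium enolate may be protonated or alkylated sluggishly. The fallback gives up catalyst control and resolves instead. It sets out from 10: Me2CuLi followed by MeI/HMPA should give the racemic trans ketone rac-(2R,3R)-2-[(3E,7E)-10-(furan-3-yl)-3,7-dimethyldeca-3,7-dien-1-yl]-2,3-dimethylcyclopentan-1-one F4. Addition of lithiated (S)-N,S-dimethyl-S-phenylsulfoximine gives diastereomeric β-hydroxysulfoximines that are separated by chromatography. The fraction derived from the (2R,3R) ketone, (2R,3R)-2-[(3E,7E)-10-(furan-3-yl)-3,7-dimethyldeca-3,7-dien-1-yl]-2,3-dimethyl-1-{[(S)-N-methyl-S-phenylsulfonimidoyl]methyl}cyclopentan-1-ol F5, is heated in toluene and reverts to the ketone, which comes back to the route at 12.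

3. Step 5. Hydroboration of the conjugated diene may be unselective (attack at the internal position or double hydroboration), and the α-iodoenone may degrade under the basic coupling conditions. The fallback builds the cyclopentenone around the chain instead. It sets out from 5: CBr4/PPh3 should give 3-[(3E,7E)-9-bromo-4,8-dimethylnona-3,7-dien-1-yl]furan F6. Alkylation of lithiated 1-(trimethylsilyl)propyne gives trimethyl[(5E,9E)-12-(furan-3-yl)-5,9-dimethyldodeca-5,9-dien-1-yn-1-yl]silane F7. K2CO3 in methanol removes silicon to give 3-[(3E,7E)-4,8-dimethyldodeca-3,7-dien-11-yn-1-yl]furan F8. A Pauson–Khand reaction with ethylene (Co2(CO)8, amine N-oxide promoter) places the alkyne substituent α to the carbonyl and comes back to the route at 10.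

Further compounds
F1 | step 7 | (2R,3R)-2-[(3E,7E)-10-(furan-3-yl)-3,7-dimethyldeca-3,7-dien-1-yl]-2,3-dimethyl-6-(trimethylsilyl)cyclohexan-1-one | O=C1C([Si](C)(C)C)CC[C@@H](C)[C@@]1(C)CC/C(C)=C/CC/C(C)=C/CCc1ccoc1
F2 | step 7 | (2R,3R)-2-[(3E,7E)-10-(furan-3-yl)-3,7-dimethyldeca-3,7-dien-1-yl]-2,3-dimethylcyclohexan-1-one | O=C1CCC[C@@H](C)[C@@]1(C)CC/C(C)=C/CC/C(C)=C/CCc1ccoc1
F3 | step 7 | (5R,6R)-6-[(3E,7E)-10-(furan-3-yl)-3,7-dimethyldeca-3,7-dien-1-yl]-5,6-dimethylcyclohex-1-en-1-yl trifluoromethanesulfonate | O=S(=O)(OC1=CCC[C@@H](C)[C@@]1(C)CC/C(C)=C/CC/C(C)=C/CCc1ccoc1)C(F)(F)F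
F4 | step 6 | rac-(2R,3R)-2-[(3E,7E)-10-(furan-3-yl)-3,7-dimethyldeca-3,7-dien-1-yl]-2,3-dimethylcyclopentan-1-one | O=C1CC[C@@H](C)[C@@]1(C)CC/C(C)=C/CC/C(C)=C/CCc1ccoc1.O=C1CC[C@H](C)[C@]1(C)CC/C(C)=C/CC/C(C)=C/CCc1ccoc1
F5 | step 6 | (2R,3R)-2-[(3E,7E)-10-(furan-3-yl)-3,7-dimethyldeca-3,7-dien-1-yl]-2,3-dimethyl-1-{[(S)-N-methyl-S-phenylsulfonimidoyl]methyl}cyclopentan-1-ol (C1 epimers) | CN=[S@](=O)(CC1(O)CC[C@@H](C)[C@@]1(C)CC/C(C)=C/CC/C(C)=C/CCc1ccoc1)c1ccccc1
F6 | step 5 | 3-[(3E,7E)-9-bromo-4,8-dimethylnona-3,7-dien-1-yl]furan | BrC/C(C)=C/CC/C(C)=C/CCc1ccoc1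
F7 | step 5 | trimethyl[(5E,9E)-12-(furan-3-yl)-5,9-dimethyldodeca-5,9-dien-1-yn-1-yl]silane | C[Si](C)(C)C#CCC/C(C)=C/CC/C(C)=C/CCc1ccoc1
F8 | step 5 | 3-[(3E,7E)-4,8-dimethyldodeca-3,7-dien-11-yn-1-yl]furan | C#CCC/C(C)=C/CC/C(C)=C/CCc1ccoc1
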